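The central benzene ring (C1 hexanoyl, C3 isobutyl arm, C5 isopropyl arm, oxygen on C2, C4, C6) alternates carbon and oxygen substituents. C5–C6 is therefore a latent ynol ether, and C4, C1, C2, C3 are a latent 3-alkoxy vinylketene. A Danheiser benzannulation exploits this. One neutral thermolysis forms C4–C5 and C6–C1 and closes the arene, joining two halves that each already carry one (R)-methine. The precursors are a 3-ethoxy-4-alkylcyclobutenone bearing the isobutyl arm and an ethoxyalkyne bearing the isopropyl arm, with both syncarpic enols masked as benzyl ethers. C1 hexanoylation and one global ether cleavage complete the route.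

Key step: step 10

Remarks
- Abbreviations: BnO-Syn = 2-(benzyloxy)-3,3,5,5-tetramethyl-4,6-dioxocyclohex-1-en-1-yl. HO-Syn is the same ring with a free enol OH. The arene numbering C1–C6 given above is used throughout.
- Assumption: the enolic triketone rings are degenerate, rapidly interconverting tautomers, so O-benzylation at either enol oxygen gives the same compound.
- A free syncarpic enol is acidic enough to add to an ynol ether or a ketene. It is therefore capped before either function is present, or kept as its enolate until it is capped.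
- Boron halides remove benzyl enol ethers at least as readily as aryl ethyl ethers, so all four ethers are cleaved in one final operation.
- Both methines are (R) in every isolated intermediate. Joining two enantioenriched halves turns most residual minor enantiomer into a separable diastereomer.

Step 1
Reactants: 1 2',4',6'-trihydroxyacetophenone
Product: 2 2-acetyl-3-hydroxy-4,4,6,6-tetramethylcyclohex-2-ene-1,5-dione
Conditions: MeI (excess), NaOMe, MeOH, reflux
Reagents that add atoms: iodomethane, CI
Why: Exhaustive dearomatising C-methylation of the phloroglucinol anion, in which the acetyl group blocks the third ring carbon so that four methyl groups end up as two gem-dimethyl pairs.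

Step 2
Reactants: 2 2-acetyl-3-hydroxy-4,4,6,6-tetramethylcyclohex-2-ene-1,5-dione
Product: 3 syncarpic acid (5-hydroxy-2,2,6,6-tetramethylcyclohex-4-ene-1,3-dione)
Conditions: 6 M aq. HCl, reflux
Reagents that add atoms: none
Why: Acid-promoted retro-Claisen deacylation removes the exocyclic acetyl group, while the ring carbonyls flanked by quaternary carbons cannot fragment in the same way.

Step 3
Reactants: 4 isovaleraldehyde; 5 (triphenylphosphoranylidene)acetaldehyde
Product: 6 (E)-5-methylhex-2-enal
Conditions: PhMe, 80 °C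
Reagents that add atoms: none
Why: Wittig olefination with a stabilised formyl ylide should give the (E)-enal as the main isomer.

Step 4
Reactants: 3 syncarpic acid; 6 (E)-5-methylhex-2-enal
Product: 7 (4R)-2-hydroxy-4-isobutyl-6,6,8,8-tetramethyl-3,4-dihydro-2H-chromene-5,7(6H,8H)-dione (lactol, both anomers)
Conditions: (S)-2-[diphenyl(trimethylsilyloxy)methyl]pyrrolidine (20 mol%), CH2Cl2, 0 °C → rt
Reagents that add atoms: none
Why: Iminium-catalysed asymmetric Michael addition of a cyclic 1,3-dicarbonyl to an aliphatic enal, in which the diphenyl(silyloxy)methyl group of the (S)-catalyst shields one face of the (E)-iminium ion, C2 of 3 attacks the open Re face of the β-carbon to set the (R)-methine, and hemiacetal closure takes the adduct out of the equilibrium.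

Step 5
Reactants: 7 lactol
Product: 9 (3R)-3-(BnO-Syn)-5-methylhexanal, via potassium enolate 8 (not isolated)
Conditions: BnBr, K2CO3, DMF, 0 °C → rt
Reagents that add atoms: benzyl bromide, BrCc1ccccc1
Why: Carbonate deprotonates only the acidic enol of the ring-opened tautomer, and Williamson-type O-alkylation is favoured because C-alkylation would build a quaternary carbon next to the branched arm; once the enol is capped, retro-Michael loss of the arm is blocked.

Step 6
Reactants: 9 (3R)-3-(BnO-Syn)-5-methylhexanal
Product: 10 (3R)-3-(BnO-Syn)-5-methylhexanoic acid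
Conditions: NaClO2, NaH2PO4, 2-methylbut-2-ene, t-BuOH/H2O, rt
Reagents that add atoms: sodium chlorite, [Na+].[O-]Cl=O
Why: Pinnick oxidation is selective for the aldehyde, and the buffer and hypochlorite scavenger leave the electron-poor benzyl enol ether and the β-stereocentre untouched.

Step 7
Reactants: 10 (3R)-3-(BnO-Syn)-5-methylhexanoic acid; 11 ethoxyacetylene
Product: 14 3-ethoxy-4-[(1R)-1-(BnO-Syn)-3-methylbutyl]cyclobut-2-en-1-one (both C4 epimers), via acid chloride 12 (not isolated), via aldoketene 13 (not isolated)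
Conditions: 1-chloro-N,N,2-trimethylprop-1-en-1-amine, CH2Cl2, 0 °C; then 11 (5 equiv), Et3N, Et2O, 0 °C → rt
Reagents that add atoms: none
Why: Neutral chloroenamine activation and amine dehydrochlorination give the aldoketene, which excess ethoxyacetylene intercepts in an electronically matched [2+2] cycloaddition (alkyne CH to the ketene carbonyl carbon), a known entry to 4-alkyl-3-ethoxycyclobutenones; the methine is untouched and the new ring stereocentre does not matter because it becomes aromatic.

Step 8
Reactants: 3 syncarpic acid; 15 isobutyraldehyde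
Product: 17 2-(2-methylpropylidene)-4,4,6,6-tetramethylcyclohexane-1,3,5-trione, via Mannich base 16 (not isolated)
Conditions: piperidine, CH2Cl2, rt; then 1 M aq. HCl, 0 °C
Reagents that add atoms: none
Why: Knoevenagel condensation run through the Mannich base, whose acid-induced amine elimination releases the exocyclic enetrione when no free syncarpic acid is left to form a bis-adduct; 17 is used at once.

Step 9
Reactants: 17 2-(2-methylpropylidene)-4,4,6,6-tetramethylcyclohexane-1,3,5-trione; 11 ethoxyacetylene
Product: 19 3-(benzyloxy)-2-[(3R)-1-ethoxy-4-methylpent-1-yn-3-yl]-4,4,6,6-tetramethylcyclohex-2-ene-1,5-dione, via ammonium enolate 18 (not isolated)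
Conditions: [Cu(MeCN)4]PF6 (10 mol%), N-PINAP (11 mol%, one antipode of the like diastereomer), i-Pr2NEt (1.2 equiv), 11 (3 equiv), PhMe, −20 °C; strip excess 11; then BnBr, n-Bu4NI (cat.), DMF, 0 °C → rt
Reagents that add atoms: benzyl bromide, BrCc1ccccc1
Why: Proposed new method: soft deprotonation of 11 by the amine at ligated monovalent copper gives a chiral copper ethoxyacetylide, which should deliver the alkynyl group to one enantiotopic face of the exocyclic C=C of 17 (a symmetrical, s-cis-locked acceptor with no E/Z issue) and set the (R)-methine under ligand control, the ligand antipode being chosen once the sense of induction is assigned; the conjugate acid of the product enolate is far stronger than the ammonium ion, so the enolate stays deprotonated, the acid-labile ynol ether never meets a free enol OH, and O-benzylation of the C-blocked enolate follows in the same flask; the closest known reaction type is the copper/P,N-ligand-catalysed enantioselective conjugate addition of terminal alkynes to alkylidene Meldrum's acids (β-isopropyl acceptors included), which has not been shown with an alkoxyacetylene or in an amine-buffered anhydrous medium.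

Step 10
Reactants: 14 3-ethoxy-4-[(1R)-1-(BnO-Syn)-3-methylbutyl]cyclobut-2-en-1-one; 19 ynol ether
Product: 24 3,5-diethoxy-2-[(1R)-1-(BnO-Syn)-3-methylbutyl]-6-[(1R)-1-(BnO-Syn)-2-methylpropyl]phenol, via vinylketene 20 (not isolated), via vinylcyclobutenone 21 (not isolated), via dienylketene 22 (not isolated), via cyclohexadienone 23 (not isolated)
Conditions: PhMe (0.5 M), sealed tube, 105 °C (19 in slight excess)
Reagents that add atoms: none
Why: Heating opens 14 by a conrotatory 4π electrocyclic reaction that cuts the bond between the carbonyl carbon (future C4) and the arm-bearing sp3 carbon (future C3), the arm turning outward to give vinylketene 20. Ynol ether 19 then adds across the ketene C=C in a [2+2] cycloaddition, its nucleophilic carbon-substituted terminus (C5) bonding to the ketene carbonyl carbon (C4) and its oxygen-bearing terminus (C6) to C1, which gives 21. A second 4π opening cuts C4–C1 to give dienylketene 22, the six-membered ring closes by a thermal disrotatory 6π electrocyclisation that re-forms C3–C4 (23), and tautomerisation delivers phenol 24. This is the Danheiser benzannulation of a cyclobutenone with an alkoxyalkyne, applied to a 3-alkoxy-4-alkyl partner so that a phloroglucinol pattern results. No stereocentre is created: the ring stereocentres of 14, 21 and 23 vanish on aromatisation, and the two (R)-methines are spectators because the medium holds neither acid nor base. The selectivity needed is the orientation of the ketene–alkyne union, which the complementary polarisation of the two partners secures, supported by a temperature below the retro-ene threshold of the ethoxyalkyne and by outward torquoselectivity, which puts the C–H bond of the arm out of reach for a 1,5-hydrogen migration.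

Step 11
Reactants: 24 benzannulation phenol; 25 hexanoyl chloride
Product: 26 1-{2,6-diethoxy-4-hydroxy-3-[(1R)-1-(BnO-Syn)-3-methylbutyl]-5-[(1R)-1-(BnO-Syn)-2-methylpropyl]phenyl}hexan-1-one
Conditions: TiCl4, CH2Cl2, −78 → −20 °C
Reagents that add atoms: none
Why: Friedel–Crafts acylation at C1, the only unsubstituted ring carbon, which lies para to the titanium phenoxide and between two ethoxy donors and should react at low temperature, where the benzyl enol ethers and the benzylic methines should hold.

Step 12
Reactants: 26 hexanoyl diethyl ether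
Product: 27 1-{2,4,6-trihydroxy-3-[(1R)-1-(HO-Syn)-3-methylbutyl]-5-[(1R)-1-(HO-Syn)-2-methylpropyl]phenyl}hexan-1-one
Conditions: BCl3, n-Bu4NI, CH2Cl2, −78 → 0 °C; then ice-cold pH 5 buffer
Reagents that add atoms: none
Why: Boron trichloride with iodide as external nucleophile cleaves primary alkyl aryl ethers and benzyl vinylogous esters by O-coordination and SN2 dealkylation; both ethoxy groups are activated by the ortho ketone and by being twisted out of conjugation between two ortho substituents, and the low temperature should keep the methines from ionising.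

Compound list
1 | 2',4',6'-trihydroxyacetophenone | CC(=O)c1c(O)cc(O)cc1O | starting material
2 | 2-acetyl-3-hydroxy-4,4,6,6-tetramethylcyclohex-2-ene-1,5-dione | CC(=O)C1=C(O)C(C)(C)C(=O)C(C)(C)C1=O | intermediate
3 | syncarpic acid | CC1(C)C(=O)C=C(O)C(C)(C)C1=O | intermediate
4 | isovaleraldehyde | CC(C)CC=O | starting material
5 | (triphenylphosphoranylidene)acetaldehyde | O=CC=P(c1ccccc1)(c1ccccc1)c1ccccc1 | starting material
6 | (E)-5-methylhex-2-enal | CC(C)C/C=C/C=O | intermediate
7 | (4R)-2-hydroxy-4-isobutyl-6,6,8,8-tetramethyl-3,4-dihydro-2H-chromene-5,7(6H,8H)-dione | OC1C[C@@H](CC(C)C)C2=C(O1)C(C)(C)C(=O)C(C)(C)C2=O | intermediate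
8 | potassium enolate of ring-opened 7, (R) | O=CC[C@@H](CC(C)C)C1=C([O-])C(C)(C)C(=O)C(C)(C)C1=O.[K+] | intermediate
9 | (3R)-3-(BnO-Syn)-5-methylhexanal | O=CC[C@@H](CC(C)C)C1=C(OCc2ccccc2)C(C)(C)C(=O)C(C)(C)C1=O | intermediate
10 | (3R)-3-(BnO-Syn)-5-methylhexanoic acid | OC(=O)C[C@@H](CC(C)C)C1=C(OCc2ccccc2)C(C)(C)C(=O)C(C)(C)C1=O | intermediate
11 | ethoxyacetylene | CCOC#C | starting material
12 | (3R)-3-(BnO-Syn)-5-methylhexanoyl chloride | ClC(=O)C[C@@H](CC(C)C)C1=C(OCc2ccccc2)C(C)(C)C(=O)C(C)(C)C1=O | intermediate
13 | (3R)-3-(BnO-Syn)-5-methylhex-1-en-1-one (aldoketene) | O=C=C[C@@H](CC(C)C)C1=C(OCc2ccccc2)C(C)(C)C(=O)C(C)(C)C1=O | intermediate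
14 | 3-ethoxy-4-[(1R)-1-(BnO-Syn)-3-methylbutyl]cyclobut-2-en-1-one, both C4 epimers | CCOC1=CC(=O)C1[C@@H](CC(C)C)C1=C(OCc2ccccc2)C(C)(C)C(=O)C(C)(C)C1=O | intermediate
15 | isobutyraldehyde | CC(C)C=O | starting material
16 | 3-hydroxy-4,4,6,6-tetramethyl-2-[2-methyl-1-(piperidin-1-yl)propyl]cyclohex-2-ene-1,5-dione (racemic Mannich base) | CC(C)C(N1CCCCC1)C1=C(O)C(C)(C)C(=O)C(C)(C)C1=O | intermediate
17 | 2-(2-methylpropylidene)-4,4,6,6-tetramethylcyclohexane-1,3,5-trione | CC(C)C=C1C(=O)C(C)(C)C(=O)C(C)(C)C1=O | intermediate
18 | ethyldiisopropylammonium enolate of 2-[(3R)-1-ethoxy-4-methylpent-1-yn-3-yl]syncarpic acid | CCOC#C[C@H](C1=C([O-])C(C)(C)C(=O)C(C)(C)C1=O)C(C)C.CC[NH+](C(C)C)C(C)C | intermediate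
19 | 3-(benzyloxy)-2-[(3R)-1-ethoxy-4-methylpent-1-yn-3-yl]-4,4,6,6-tetramethylcyclohex-2-ene-1,5-dione | CCOC#C[C@H](C1=C(OCc2ccccc2)C(C)(C)C(=O)C(C)(C)C1=O)C(C)C | intermediate
20 | (3Z,5R)-3-ethoxy-5-(BnO-Syn)-7-methylocta-1,3-dien-1-one (vinylketene, arm outward) | O=C=C/C(OCC)=C/[C@@H](CC(C)C)C1=C(OCc2ccccc2)C(C)(C)C(=O)C(C)(C)C1=O | intermediate
21 | 3-ethoxy-2-(isopropyl arm)-4-[1-ethoxy-2-(isobutyl arm)vinyl]cyclobut-2-en-1-one, methines as in 14 and 19 | CCOC1=C([C@H](C2=C(OCc3ccccc3)C(C)(C)C(=O)C(C)(C)C2=O)C(C)C)C(=O)C1/C(OCC)=C/[C@@H](CC(C)C)C4=C(OCc5ccccc5)C(C)(C)C(=O)C(C)(C)C4=O | intermediate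
22 | 3,5-diethoxy dienylketene carrying both arms, methines as in 14 and 19 | O=C=C([C@H](C2=C(OCc3ccccc3)C(C)(C)C(=O)C(C)(C)C2=O)C(C)C)/C(OCC)=C\C(OCC)=C\[C@@H](CC(C)C)C4=C(OCc5ccccc5)C(C)(C)C(=O)C(C)(C)C4=O | intermediate
23 | 3,5-diethoxy-2-(isopropyl arm)-6-(isobutyl arm)cyclohexa-2,4-dien-1-one, methines as in 14 and 19 | CCOC1=CC(OCC)=C([C@H](C2=C(OCc3ccccc3)C(C)(C)C(=O)C(C)(C)C2=O)C(C)C)C(=O)C1[C@@H](CC(C)C)C4=C(OCc5ccccc5)C(C)(C)C(=O)C(C)(C)C4=O | intermediate
24 | 3,5-diethoxy-2-[(1R)-1-(BnO-Syn)-3-methylbutyl]-6-[(1R)-1-(BnO-Syn)-2-methylpropyl]phenol | c1c(OCC)c([C@@H](CC(C)C)C2=C(OCc3ccccc3)C(C)(C)C(=O)C(C)(C)C2=O)c(O)c([C@H](C2=C(OCc3ccccc3)C(C)(C)C(=O)C(C)(C)C2=O)C(C)C)c1OCC | intermediate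
25 | hexanoyl chloride | CCCCCC(=O)Cl | starting material
26 | 1-{2,6-diethoxy-4-hydroxy-3-[(1R)-1-(BnO-Syn)-3-methylbutyl]-5-[(1R)-1-(BnO-Syn)-2-methylpropyl]phenyl}hexan-1-one | CCCCCC(=O)c1c(OCC)c([C@@H](CC(C)C)C2=C(OCc3ccccc3)C(C)(C)C(=O)C(C)(C)C2=O)c(O)c([C@H](C2=C(OCc3ccccc3)C(C)(C)C(=O)C(C)(C)C2=O)C(C)C)c1OCC | intermediate
27 | 1-{2,4,6-trihydroxy-3-[(1R)-1-(HO-Syn)-3-methylbutyl]-5-[(1R)-1-(HO-Syn)-2-methylpropyl]phenyl}hexan-1-one | CCCCCC(=O)c1c(O)c([C@@H](CC(C)C)C2=C(O)C(C)(C)C(=O)C(C)(C)C2=O)c(O)c([C@H](C2=C(O)C(C)(C)C(=O)C(C)(C)C2=O)C(C)C)c1O | target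

Total step count: 12. Longest linear sequence: 9 steps (1, 2, 4, 5, 6, 7, 10, 11, 12).

Steps most likely to fail

1. Step 9. The amine may deconjugate 17 by γ-deprotonation before the alkynyl group is transferred. An unligated background addition may erode facial selectivity. Adventitious protonation of 18 would let the enol oxygen add to the ynol ether. The fallback uses known chemistry, sets out from 17 and 11, and returns at 24. Deprotonation of 11 with EtMgBr in THF gives ethoxyethynylmagnesium bromide F1. Its uncatalysed 1,4-addition to 17 at −78 °C gives the racemic bromomagnesium enolate F2. Adding DMF, n-Bu4NI and BnBr without any protic quench gives the racemic ynol ether F3. F3 is used in at least twofold excess in step 10 with enantiopure 14. The product is then 24 together with its isopropyl-arm (1S)-epimer F4. These are diastereomers, so they can be parted on silica or by achiral preparative HPLC, and the route continues from 24.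

2. Step 10. The donor-stabilised cyclobutenone may open only at temperatures where 19 loses ethylene by retro-ene fragmentation. The bulky propargylic substituent may also slow the [2+2] step enough for the vinylketene to dimerise or be trapped by a neighbouring vinylogous ester carbonyl. The fallback reaches vinylketene 20 without any ring opening. It sets out from 10 (through 12) and returns at 20, hence at 24.
   - Acylation of potassium ethyl malonate with 12 (MgCl2, Et3N, MeCN) and decarboxylation in the flask gives ethyl (5R)-5-(BnO-Syn)-7-methyl-3-oxooctanoate F5.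
   - Triethyl orthoformate with catalytic acid gives ethyl (2E,5R)-3-ethoxy-5-(BnO-Syn)-7-methyloct-2-enoate F6.
   - LiOH gives (2E,5R)-3-ethoxy-5-(BnO-Syn)-7-methyloct-2-enoic acid F7.
   - The chloroenamine reagent of step 7 gives (2E,5R)-3-ethoxy-5-(BnO-Syn)-7-methyloct-2-enoyl chloride F8.
   - Slow addition of F8 to Et3N and 19 at room temperature generates 20 by 1,4-dehydrochlorination.

   The cycloaddition to 21 then runs far below the retro-ene threshold, and only the reorganisation of 21 needs gentle heating (about 80 °C).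

3. Step 12. Dealkylation may stall after the first aryl ether, once the boron aryloxide has tied up the ketone. Forcing the reaction may ionise a benzylic C–C bond (epimerisation) or close a pyran ring between a phenol and an enol. The fallback sets out from 26 and returns at 27, and it splits the two ether types between two unrelated mechanisms. Hydrogenolysis (H2, Pd/C, EtOAc) removes both benzyl groups under neutral conditions and gives the target's 2,6-di-O-ethyl ether F9. The ethyl groups are then taken off with the hard-acid/soft-nucleophile pair AlCl3/EtSH in CH2Cl2 at 0 °C. Here an external thiol performs the SN2 step, so the second ether does not depend on a free ketone.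

Further compounds
F1 | step 9 | ethoxyethynylmagnesium bromide | CCOC#C[Mg]Br
F2 | step 9 | racemic bromomagnesium enolate of 2-(1-ethoxy-4-methylpent-1-yn-3-yl)syncarpic acid | CCOC#CC(C(C)C)C1=C(O[Mg]Br)C(C)(C)C(=O)C(C)(C)C1=O
F3 | step 9 | racemic ynol ether (racemate of 19) | CCOC#CC(C(C)C)C1=C(OCc2ccccc2)C(C)(C)C(=O)C(C)(C)C1=O
F4 | step 9 | isopropyl-arm (1S)-epimer of 24 | c1c(OCC)c([C@@H](CC(C)C)C2=C(OCc3ccccc3)C(C)(C)C(=O)C(C)(C)C2=O)c(O)c([C@@H](C2=C(OCc3ccccc3)C(C)(C)C(=O)C(C)(C)C2=O)C(C)C)c1OCC
F5 | step 10 | ethyl (5R)-5-(BnO-Syn)-7-methyl-3-oxooctanoate | CCOC(=O)CC(=O)C[C@@H](CC(C)C)C1=C(OCc2ccccc2)C(C)(C)C(=O)C(C)(C)C1=O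
F6 | step 10 | ethyl (2E,5R)-3-ethoxy-5-(BnO-Syn)-7-methyloct-2-enoate | CCOC(=O)/C=C(OCC)\C[C@@H](CC(C)C)C1=C(OCc2ccccc2)C(C)(C)C(=O)C(C)(C)C1=O
F7 | step 10 | (2E,5R)-3-ethoxy-5-(BnO-Syn)-7-methyloct-2-enoic acid | OC(=O)/C=C(OCC)\C[C@@H](CC(C)C)C1=C(OCc2ccccc2)C(C)(C)C(=O)C(C)(C)C1=O
F8 | step 10 | (2E,5R)-3-ethoxy-5-(BnO-Syn)-7-methyloct-2-enoyl chloride | ClC(=O)/C=C(OCC)\C[C@@H](CC(C)C)C1=C(OCc2ccccc2)C(C)(C)C(=O)C(C)(C)C1=O
F9 | step 12 | 2,6-di-O-ethyl ether of the target | CCCCCC(=O)c1c(OCC)c([C@@H](CC(C)C)C2=C(O)C(C)(C)C(=O)C(C)(C)C2=O)c(O)c([C@H](C2=C(O)C(C)(C)C(=O)C(C)(C)C2=O)C(C)C)c1OCC
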